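The butanolide is disconnected into a two-carbon alkene unit (C3–C4) and the three-atom C2(=O)–O1–C5H2 unit. The feature exploited is that C3 lies β and C4 α to the exocyclic carbonyl on C4, so an enoyl acceptor can take a nucleophilic alkoxycarbonyl radical at C3 and then alkylate as an enolate at C4. In one operation a chloromethoxycarbonyl radical, released from a redox-active oxalate, adds enantioselectively to an (E)-4-aryl-but-2-enoyl pyrazole bound to a chiral-at-rhodium Lewis acid, and the enolate closes on the chloromethyl group (formal (3+2) annulation). The pyrazole amide is then exchanged for the aryl ketone and the benzyl ethers are removed.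

Key step: step 5

Assumption: the Δ enantiomer of the rhodium catalyst is taken to leave the Re face of the β-carbon of the chelated enoyl pyrazole open; if the opposite sense is found, the Λ enantiomer is used and nothing else changes.

Step 1
Reactants: 1 eugenol (4-allyl-2-methoxyphenol)
Product: 2 4-allyl-1-(benzyloxy)-2-methoxybenzene
Conditions: BnBr, K2CO3, acetone, reflux
Reagents that add atoms: benzyl bromide, BrCc1ccccc1
Why: Williamson ether synthesis of the phenoxide on a benzylic bromide should mask the phenol for the radical, enolate and Grignard steps that follow.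

Step 2
Reactants: 3 3,5-dimethyl-1H-pyrazole; 4 acryloyl chloride
Product: 5 1-(3,5-dimethyl-1H-pyrazol-1-yl)prop-2-en-1-one
Conditions: Et3N, CH2Cl2, 0 °C
Reagents that add atoms: none
Why: N-acylation of the pyrazole N–H by the acid chloride should be faster at 0 °C than aza-Michael addition to the acrylamide formed.

Step 3
Reactants: 2 4-allyl-1-(benzyloxy)-2-methoxybenzene; 5 1-(3,5-dimethyl-1H-pyrazol-1-yl)prop-2-en-1-one (2 equiv)
Product: 6 (E)-4-[4-(benzyloxy)-3-methoxyphenyl]-1-(3,5-dimethyl-1H-pyrazol-1-yl)but-2-en-1-one
Conditions: RuCl2(H2IMes)(=CH-C6H4-2-O-i-Pr) (second-generation Hoveyda–Grubbs catalyst, 5 mol%), 1,4-benzoquinone (10 mol%), CH2Cl2, 40 °C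
Reagents that add atoms: none
Why: Olefin cross-metathesis of an allylarene with an electron-poor acryloyl partner should give the E-enoyl amide under neutral conditions, with benzoquinone suppressing migration of the double bond toward the arene.

Step 4
Reactants: 7 N-hydroxyphthalimide; 8 oxalyl chloride (excess)
Product: 10 chloromethyl 1,3-dioxoisoindolin-2-yl oxalate, via N-phthalimidoyl chlorooxalate 9 (not isolated)
Conditions: (i) CH2Cl2, 0 °C to rt, then evaporation of excess 8; (ii) paraformaldehyde, ZnCl2 (5 mol%), CH2Cl2, rt
Reagents that add atoms: paraformaldehyde (as formaldehyde), C=O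
Why: O-acylation of the N-hydroxy imide by excess oxalyl chloride should stop at the mono-chlorooxalate, and ZnCl2-catalysed insertion of formaldehyde into the remaining acyl chloride (α-chloroalkyl ester formation) should install the chloromethyl ester without touching the N–O ester.

Step 5
Reactants: 6 (E)-4-[4-(benzyloxy)-3-methoxyphenyl]-1-(3,5-dimethyl-1H-pyrazol-1-yl)but-2-en-1-one; 10 chloromethyl 1,3-dioxoisoindolin-2-yl oxalate (1.5 equiv)
Product: 12 (3R,4R)-3-[4-(benzyloxy)-3-methoxybenzyl]-4-(3,5-dimethyl-1H-pyrazole-1-carbonyl)oxolan-2-one, via open-chain chloromethyl ester adduct 11 (not isolated)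
Conditions: (i) Δ-[Rh(ptbt)2(MeCN)2]PF6 (ptbt = C,N-cyclometalated 5-tert-butyl-2-phenylbenzothiazole; trivalent rhodium; 5 mol%), Hantzsch ester (diethyl 2,6-dimethyl-1,4-dihydropyridine-3,5-dicarboxylate, 1.5 equiv), THF, blue LEDs, rt, degassed; (ii) MgBr2·OEt2, i-Pr2NEt, 0 °C to rt, dark, same flask
Reagents that add atoms: none
Why: Proposed new method: photoexcited Hantzsch ester should reduce the N-acyloxyphthalimide 10, which loses phthalimide anion and CO2 to give the nucleophilic chloromethoxycarbonyl σ-radical; this adds to the β-carbon of 6 held s-cis in an N,O-chelate on the rhodium Lewis acid (C2–C3 bond of the lactone), the rhodium enolate radical is reduced and protonated to 11, and soft enolisation with MgBr2/i-Pr2NEt then lets the α-carbon displace halide from the chloromethyl ester (C4–C5 bond). The closest known reactions are the enantioselective Giese additions of N-acyloxyphthalimide-derived radicals to α,β-unsaturated N-acylpyrazoles under this type of rhodium catalyst with Hantzsch ester, the Giese addition of the methoxycarbonyl radical from methyl N-phthalimidoyl oxalate, and radical–polar crossover annulations in which an enolate closes onto a halide. The lactone ring closes by 5-exo-tet C-alkylation, since O-alkylation would need a seven-membered ring. C-3 is set by the catalyst, whose cyclometalated ligand should block the Si face of the β-carbon so that the radical enters on the Re face and gives (R); C-4 is set trans to the benzyl group by the substrate during ring closure and is held there by equilibration through the enolate. The step needs β-regioselectivity, secured by the LUMO-lowering chelate and the nucleophilic character of the radical, and it needs the radical to be trapped before it loses CO2, secured by the activated acceptor; ring opening of the product by E1cB is disfavoured because the C5–O bond lies in the plane of the exocyclic enolate.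

Step 6
Reactants: 12 (3R,4R)-3-[4-(benzyloxy)-3-methoxybenzyl]-4-(3,5-dimethyl-1H-pyrazole-1-carbonyl)oxolan-2-one; 13 1-(benzyloxy)-4-bromo-2-methoxybenzene
Product: 15 (3R,4R)-4-[4-(benzyloxy)-3-methoxybenzoyl]-3-[4-(benzyloxy)-3-methoxybenzyl]oxolan-2-one, via arylmagnesium bromide 14 (not isolated)
Conditions: 13, Mg, THF, rt; then 12, THF, −78 °C; aq. NH4Cl
Reagents that add atoms: none
Why: Grignard acylation by the N-acylpyrazole should stop at the ketone because the magnesium-chelated tetrahedral adduct persists at −78 °C, the activated amide should react well before the lactone, and C-4 should stay in the thermodynamically preferred trans arrangement.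

Step 7
Reactants: 15 (3R,4R)-4-[4-(benzyloxy)-3-methoxybenzoyl]-3-[4-(benzyloxy)-3-methoxybenzyl]oxolan-2-one
Product: 16 (3R,4R)-4-(4-hydroxy-3-methoxybenzoyl)-3-(4-hydroxy-3-methoxybenzyl)oxolan-2-one
Conditions: H2 (1 atm), Pd/C, EtOAc, rt
Reagents that add atoms: none
Why: Hydrogenolysis of the two benzyl ethers under neutral conditions should free both phenols without epimerisation or β-elimination, the para-oxygenated aryl ketone being reduced much more slowly than the O-benzyl groups are cleaved.

Compound list
1 | eugenol (4-allyl-2-methoxyphenol) | C=CCc1ccc(O)c(OC)c1 | starting material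
2 | 4-allyl-1-(benzyloxy)-2-methoxybenzene | C=CCc1ccc(OCc2ccccc2)c(OC)c1 | intermediate
3 | 3,5-dimethyl-1H-pyrazole | Cc1cc(C)[nH]n1 | starting material
4 | acryloyl chloride | C=CC(=O)Cl | starting material
5 | 1-(3,5-dimethyl-1H-pyrazol-1-yl)prop-2-en-1-one | C=CC(=O)n1nc(C)cc1C | intermediate
6 | (E)-4-[4-(benzyloxy)-3-methoxyphenyl]-1-(3,5-dimethyl-1H-pyrazol-1-yl)but-2-en-1-one | COc1cc(C/C=C/C(=O)n2nc(C)cc2C)ccc1OCc1ccccc1 | intermediate
7 | N-hydroxyphthalimide | O=C1c2ccccc2C(=O)N1O | starting material
8 | oxalyl chloride | ClC(=O)C(=O)Cl | starting material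
9 | 1,3-dioxoisoindolin-2-yl chlorooxoacetate (N-phthalimidoyl chlorooxalate) | ClC(=O)C(=O)ON1C(=O)c2ccccc2C1=O | intermediate
10 | chloromethyl 1,3-dioxoisoindolin-2-yl oxalate | ClCOC(=O)C(=O)ON1C(=O)c2ccccc2C1=O | intermediate
11 | chloromethyl (2R)-2-[4-(benzyloxy)-3-methoxybenzyl]-4-(3,5-dimethyl-1H-pyrazol-1-yl)-4-oxobutanoate | COc1cc(C[C@@H](C(=O)OCCl)CC(=O)n2nc(C)cc2C)ccc1OCc1ccccc1 | intermediate
12 | (3R,4R)-3-[4-(benzyloxy)-3-methoxybenzyl]-4-(3,5-dimethyl-1H-pyrazole-1-carbonyl)oxolan-2-one | COc1cc(C[C@H]2C(=O)OC[C@@H]2C(=O)n2nc(C)cc2C)ccc1OCc1ccccc1 | intermediate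
13 | 1-(benzyloxy)-4-bromo-2-methoxybenzene | COc1cc(Br)ccc1OCc1ccccc1 | starting material
14 | [4-(benzyloxy)-3-methoxyphenyl]magnesium bromide | COc1cc([Mg]Br)ccc1OCc1ccccc1 | intermediate
15 | (3R,4R)-4-[4-(benzyloxy)-3-methoxybenzoyl]-3-[4-(benzyloxy)-3-methoxybenzyl]oxolan-2-one | COc1cc(C[C@H]2C(=O)OC[C@@H]2C(=O)c2ccc(OCc3ccccc3)c(OC)c2)ccc1OCc1ccccc1 | intermediate
16 | (3R,4R)-4-(4-hydroxy-3-methoxybenzoyl)-3-(4-hydroxy-3-methoxybenzyl)oxolan-2-one | COc1cc(C[C@H]2C(=O)OC[C@@H]2C(=O)c2ccc(O)c(OC)c2)ccc1O | target

Total step count: 7. Longest linear sequence: 5 steps (steps 1, 3, 5, 6, 7).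

Steps most likely to fail

Step 5 (proposed new method). The alkoxycarbonyl radical may lose CO2 before it adds, the double bond of the acceptor may migrate into conjugation with the arene on the Lewis acid, the chloromethyl ester may alkylate phthalimide instead of closing the ring, or facial discrimination may be insufficient. The fallback brings in the C2 carboxyl carbon as nitromethane by known polar chemistry and sets out from 6. Conjugate addition of nitromethane catalysed by Ni(ClO4)2·3H2O and 4,6-dibenzofurandiyl-2,2'-bis(4-phenyloxazoline) (ligand enantiomer chosen for (R)) with 2,2,6,6-tetramethylpiperidine in THF should give (3R)-3-[4-(benzyloxy)-3-methoxybenzyl]-1-(3,5-dimethyl-1H-pyrazol-1-yl)-4-nitrobutan-1-one F1. After deprotonation of the nitro group with LiN(SiMe3)2 at −78 °C, the arylmagnesium bromide 14 should convert the pyrazole amide into (3R)-3-[4-(benzyloxy)-3-methoxybenzyl]-1-[4-(benzyloxy)-3-methoxyphenyl]-4-nitrobutan-1-one F2. NaNO2 and AcOH in DMSO should oxidise the primary nitro group to (2R)-2-[4-(benzyloxy)-3-methoxybenzyl]-4-[4-(benzyloxy)-3-methoxyphenyl]-4-oxobutanoic acid F3. Aqueous formaldehyde with K2CO3 should hydroxymethylate the ketone α-carbon, and acidification should lactonise to the trans lactone 15, where the fallback rejoins the route, so that step 6 is not needed.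

Step 4. The chlorooxalate may decarbonylate or lose its N–O ester under the Lewis acid, and the product may hydrolyse during isolation. The fallback introduces the chloromethyl group by carboxylate alkylation and forms the N–O ester last under neutral conditions; it sets out from 8. One equivalent of tert-butanol should give tert-butyl chlorooxoacetate F4, and water should then give tert-butyl hydrogen oxalate F5. Chloromethyl chlorosulfate (NaHCO3, Bu4NHSO4, CH2Cl2/H2O) should give tert-butyl chloromethyl oxalate F6, and TFA in CH2Cl2 should give chloromethyl hydrogen oxalate F7. N,N'-Diisopropylcarbodiimide should couple F7 with 7 to give 10, where the fallback rejoins the route.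

Step 6. The Grignard reagent may enolise C-4, leading to β-elimination of the lactone carboxylate or epimerisation, or it may attack the lactone carbonyl. The fallback replaces the basic organometallic by a neutral cross-coupling and sets out from 12. Ethanethiol with catalytic Et3N in CH2Cl2 should give S-ethyl (3R,4R)-4-[4-(benzyloxy)-3-methoxybenzyl]-5-oxooxolane-3-carbothioate F8. Liebeskind–Srogl coupling of F8 with [4-(benzyloxy)-3-methoxyphenyl]boronic acid (Pd2(dba)3, tri(2-furyl)phosphine, copper thiophene-2-carboxylate CuTC of monovalent copper, THF, 50 °C) should give 15, where the fallback rejoins the route.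

Further compounds
F1 | step 5 | (3R)-3-[4-(benzyloxy)-3-methoxybenzyl]-1-(3,5-dimethyl-1H-pyrazol-1-yl)-4-nitrobutan-1-one | COc1cc(C[C@@H](C[N+](=O)[O-])CC(=O)n2nc(C)cc2C)ccc1OCc1ccccc1
F2 | step 5 | (3R)-3-[4-(benzyloxy)-3-methoxybenzyl]-1-[4-(benzyloxy)-3-methoxyphenyl]-4-nitrobutan-1-one | COc1cc(C[C@@H](C[N+](=O)[O-])CC(=O)c2ccc(OCc3ccccc3)c(OC)c2)ccc1OCc1ccccc1
F3 | step 5 | (2R)-2-[4-(benzyloxy)-3-methoxybenzyl]-4-[4-(benzyloxy)-3-methoxyphenyl]-4-oxobutanoic acid | COc1cc(C[C@@H](C(=O)O)CC(=O)c2ccc(OCc3ccccc3)c(OC)c2)ccc1OCc1ccccc1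
F4 | step 4 | tert-butyl chlorooxoacetate | CC(C)(C)OC(=O)C(=O)Cl
F5 | step 4 | tert-butyl hydrogen oxalate | CC(C)(C)OC(=O)C(=O)O
F6 | step 4 | tert-butyl chloromethyl oxalate | CC(C)(C)OC(=O)C(=O)OCCl
F7 | step 4 | chloromethyl hydrogen oxalate | OC(=O)C(=O)OCCl
F8 | step 6 | S-ethyl (3R,4R)-4-[4-(benzyloxy)-3-methoxybenzyl]-5-oxooxolane-3-carbothioate | COc1cc(C[C@H]2C(=O)OC[C@@H]2C(=O)SCC)ccc1OCc1ccccc1
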